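**Proposed synthesis of the target (18): carbon monoxide inserted between a ring A iodide and an (E)-styrylboronate**

## Analysis of the target

The target 18 is a chalcone whose ring A (C1'–C6') is pentasubstituted: the enone carbonyl on C1', hydroxyl groups on C2' and C4', a five-carbon side chain on C3' between them, a methoxy group on C6', and hydrogen only on C5'. Ring B is a 4-hydroxyphenyl group attached through Cα=Cβ. There is no stereogenic centre; the stereochemistry consists of two alkene geometries, E at Cα=Cβ and Z at C1''=C2'' of the side chain, which ends in the tertiary carbinol C3''. The Z geometry holds the C3''–OH within reach of the 2'-OH and 4'-OH, so any Brønsted or Lewis acid closes a 2,2-dimethylchromene with loss of water, and a free 2'-phenoxide can add to the enone to give a flavanone. The difficulty is therefore to acylate a crowded, electron-rich ring without acid, to fix the substitution pattern of ring A, and to make and keep the less stable Z alkene. The strategy rests first on the ketone carbon, which is bonded only to C1' of ring A and to Cα and can therefore be supplied as carbon monoxide between an iodide on C1' and a styryl nucleophile. It rests second on C3', whose two flanking oxygens and cis C1''=C2''–C3'' chain map onto C4a, C4, C3 and C2 of a coumarin.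

## Retrosynthetic reasoning

18 from 17. The last operation should break only oxygen–silicon bonds. The three phenols of 18 are therefore carried in 17 as tert-butyldimethylsilyl ethers, which a buffered fluoride source removes without acid and without long-lived phenoxide. The tertiary alcohol is left free throughout, because it is inert to the chemistry planned and any protecting group on it would need a separate removal.

17 from 11, 15 and 16. Both bonds to the carbonyl carbon are cut, C1'–C(=O) and C(=O)–Cα. Cutting Cα=Cβ instead would demand an acetyl group on C1', which itself calls for an acylation of ring A and then a strongly basic condensation. Cutting only C1'–C(=O) would mean acylating ring A under Lewis acid, which the side chain does not survive. The three-component disconnection is convergent: the iodide 11 carries the Z alkene, the boronate 15 carries the E alkene, and carbon monoxide 16 supplies the ketone. The forward reaction must take up 16 before the two organic partners couple directly, and must keep both alkene geometries.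

15 from 13 and 14, and 13 from 12. The Cβ–aryl bond is cut, so that the E alkenylboronate arises from the vinylboronate 14 and the silylated iodophenol 13 by a Heck-type arylation; 13 is the silyl ether of 12.

11 from 10. Only the two O–Si bonds on the phenols are cut. The forward silylation must leave the tertiary alcohol alone and must not expose the triol 10 to acid.

10 from 7 and 8, through 9. The two C3''–CH3 bonds are cut, which turns C3'' into a lactone carbonyl and one of the oxygens beside the side chain into the ring oxygen of a coumarin. The lactone ring allows only the cis arrangement at C3=C4, so the Z geometry is fixed by a ring. Opening the lactone also makes the two oxygens next to the side chain equivalent, so the acyl position in 10 does not depend on whether the iodine sat on C8 or on C6 of the coumarin.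

7 from 6. The C–I bond is cut at the coumarin stage, where the alkene is part of a conjugated lactone and is deactivated toward electrophilic iodine, so only the phenolic ring reacts.

6 from 2 and 3, through 4 and 5. The C3=C4 bond and the lactone C–O bond are cut. Aldehyde 2 is symmetric, so lactonisation onto either ortho phenol gives the same coumarin.

2 from 1. The O–CH3 bond is cut; the forward reaction has to pick the phenol para to the formyl group out of three.

## Alternatives that were turned down

Alternative 1: Ring A itself is disconnected, into 3-methoxycyclobut-2-en-1-one A2 and the Z-enynyl silyl ether A3, which already carries the side chain. On heating, A2 opens to a vinylketene, adds to the siloxyalkyne of A3 in a [2+2] sense, reopens, closes by a 6π electrocyclisation and tautomerises to the phenol A1.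
- For: the four substituents of A1 are placed by connectivity alone, and the three oxygens emerge differentiated (methoxy from A2, silyl ether from A3, free phenol from the ketene carbon). On this point it is stronger than the chosen route, which relies on a selective O-methylation in step 1.
- Against: A3 is a Z-enyne with a siloxyalkyne terminus and takes several stereocontrolled steps to make. Its Z alkene must survive a thermal cascade. A1 still has no carbon on C1', so the acid-free acylation of ring A remains unsolved and would have to be added afterwards.
- Comparison: the chosen route buys the aromatic ring, fixes the Z alkene in a lactone ring, and spends its key step on the acylation that this alternative leaves open.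

Alternative 2: The C1''=C2'' bond is disconnected. The precursor is the bis-silyl ether A5, a 2-vinylresorcinol core in which each phenol oxygen carries a diisopropylsilylene tether to a 2-methylbut-3-en-2-yloxy group. Ring-closing metathesis with the second-generation Grubbs catalyst RuCl2(=CHPh)(H2IMes)(PCy3) would join the aryl vinyl group to one tethered vinyl group and give the eight-membered cyclic silaketal A4, the second tether remaining as a silyl ether.
- For: the medium ring enforces the Z geometry, and the tether masks a phenol and the tertiary alcohol together, so chromene closure is blocked structurally. On protection of the side chain it is stronger than the chosen route, which leaves the tertiary alcohol free.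
- Against: both alkenes of A5 are poor metathesis partners, a styrene flanked by two ortho oxygens and a vinyl group on a fully substituted allylic carbon. An eight-membered ring closes slowly, and the spare tether invites oligomerisation. Mixed aryloxy/tert-alkoxy silanes such as A5 are laborious to make and hydrolytically fragile. A4 still needs iodination or acylation at C1' and removal of the silicon tethers.
- Comparison: the chosen route uses the same idea, a ring that holds the cis alkene, but the ring is a lactone made in one step whose opening also installs both methyl groups.

Alternative 3: The two C3''–CH3 bonds are disconnected in the coumarin A7, which already carries a 1-hydroxyethyl group on the future C1'. Excess 8 with CeCl3 opens the lactone of A7 to the racemic tetraol A6. Oxidation to the methyl ketone A8 and base-mediated condensation with 4-hydroxybenzaldehyde A9 would complete the chalcone.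
- For: the Z alkene is set exactly as in step 4 of the chosen route, so on that point the two are equal. The aldol condensation is the most established way to make a chalcone and needs neither palladium nor carbon monoxide; on that point it is stronger.
- Against: after A6 the fragile Z allylic alcohol and the free phenols must pass through an oxidation of an ortho- and para-hydroxybenzylic alcohol, which is prone to quinone methide formation. In the condensation of A8 with A9 they must then survive prolonged strong base, under which a 2'-phenoxide can close onto the enone. Protecting groups would add steps, and the two-carbon handle of A7 has to be put on the coumarin by an acylation first.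
- Comparison: the chosen route is convergent and, once the Z alkene exists, exposes it only to a silylation, a weakly basic palladium coupling and buffered fluoride.

Key step: step 8

Remark on the chemistry: the iodination in step 3 is written for C8 of the coumarin. Iodination at C6 would lead to the same compound 10 after step 4, because opening the lactone turns C6 and C8 into equivalent ring positions.

## Route

Step 1
Reactants: 1 2,4,6-trihydroxybenzaldehyde
Product: 2 2,6-dihydroxy-4-methoxybenzaldehyde
Conditions: Me2SO4 (1.0 equiv), K2CO3 (1.0 equiv), acetone, 0 °C to rt
Reagents that add atoms: dimethyl sulfate, COS(=O)(=O)OC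
Why: Williamson O-methylation; the 4-OH is para to the formyl group, unchelated and least hindered, so it is the most acidic phenol and should react first with one equivalent of base. The hard electrophile favours O- over C-methylation of the phloroglucinol ring.

Step 2
Reactants: 2 2,6-dihydroxy-4-methoxybenzaldehyde; 3 ethyl (triphenylphosphoranylidene)acetate
Product: 6 5-hydroxy-7-methoxycoumarin, via ethyl (E)-2,6-dihydroxy-4-methoxycinnamate 4 (not isolated), via ethyl (Z)-2,6-dihydroxy-4-methoxycinnamate 5 (not isolated)
Conditions: PhNEt2, reflux
Reagents that add atoms: none
Why: Wittig olefination followed by thermal E-to-Z isomerisation and lactonisation; the stabilised ylide gives mainly the E ester 4, which equilibrates at this temperature with the Z ester 5, and 5 is trapped by an ortho phenol with loss of ethanol. Because 2 is symmetric, either phenol gives the same coumarin, and the ring fixes the cis relation that becomes the Z side chain.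

Step 3
Reactants: 6 5-hydroxy-7-methoxycoumarin
Product: 7 5-hydroxy-8-iodo-7-methoxycoumarin
Conditions: NIS (1.0 equiv), DMF, 0 °C to rt, dark
Reagents that add atoms: N-iodosuccinimide, O=C1CCC(=O)N1I
Why: Electrophilic aromatic iodination of a phenol; C8 is para to the free 5-OH and ortho to the methoxy group, while C3=C4 is deactivated as part of the unsaturated lactone, and one equivalent of reagent limits diiodination. Should iodine enter at C6 instead, nothing is lost, because the lactone opening of step 4 makes C6 and C8 the same ring position, so the mono-iodinated material is carried on without sorting it by position.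

Step 4
Reactants: 7 5-hydroxy-8-iodo-7-methoxycoumarin; 8 methylmagnesium bromide
Product: 10 2-[(Z)-3-hydroxy-3-methylbut-1-enyl]-4-iodo-5-methoxybenzene-1,3-diol, via (Z)-4-(2,6-dihydroxy-3-iodo-4-methoxyphenyl)but-3-en-2-one 9 (not isolated)
Conditions: 8 (6 equiv), anhydrous CeCl3 (3 equiv), THF, −40 to 0 °C; sat. aq NH4Cl, 0 °C; crude product used directly
Reagents that add atoms: none
Why: Double 1,2-addition of a methyl Grignard reagent to a lactone; one equivalent deprotonates the phenol, the next opens the lactone to the Z enone 9 (as its bis-phenoxide) and a further one adds to the ketone, the cis geometry being inherited from the ring. CeCl3 suppresses conjugate addition and enolisation of 9, the electron-rich aryl iodide does not exchange with 8 at this temperature, and the near-neutral quench avoids closure to a chromene.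

Step 5
Reactants: 10 2-[(Z)-3-hydroxy-3-methylbut-1-enyl]-4-iodo-5-methoxybenzene-1,3-diol
Product: 11 (Z)-4-[2,6-bis(tert-butyldimethylsilyloxy)-3-iodo-4-methoxyphenyl]-2-methylbut-3-en-2-ol
Conditions: TBSCl (3 equiv), imidazole (6 equiv), DMF, rt to 40 °C
Reagents that add atoms: tert-butyldimethylsilyl chloride, CC(C)(C)[Si](C)(C)Cl
Why: Silylation of phenols; the tertiary alcohol does not react with the silyl chloride under these conditions, so only the two phenols are capped, the one between iodine and the side chain needing the gentle warming. Using crude 10 at once keeps the acid-sensitive Z allylic alcohol off silica gel until both neighbouring phenols are masked.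

Step 6
Reactants: 12 4-iodophenol
Product: 13 tert-butyl(4-iodophenoxy)dimethylsilane
Conditions: TBSCl, imidazole, CH2Cl2, rt
Reagents that add atoms: tert-butyldimethylsilyl chloride, CC(C)(C)[Si](C)(C)Cl
Why: Standard silylation of an unhindered phenol.

Step 7
Reactants: 13 tert-butyl(4-iodophenoxy)dimethylsilane; 14 vinylboronic acid pinacol ester
Product: 15 (E)-2-[4-(tert-butyldimethylsilyloxy)phenyl]ethenylboronic acid pinacol ester
Conditions: Pd(OAc)2 (5 mol%), PPh3 (10 mol%), n-Bu3N, toluene, 110 °C
Reagents that add atoms: none
Why: Heck–Mizoroki arylation of a vinylboronate; with an anhydrous amine base the boronate is not activated for transmetalation, so the arylpalladium species adds across the vinyl group. Syn β-hydride elimination then gives the E alkenylboronate with the C–B bond intact.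

Step 8
Reactants: 11 (Z)-4-[2,6-bis(tert-butyldimethylsilyloxy)-3-iodo-4-methoxyphenyl]-2-methylbut-3-en-2-ol; 15 (E)-2-[4-(tert-butyldimethylsilyloxy)phenyl]ethenylboronic acid pinacol ester; 16 carbon monoxide
Product: 17 (E)-1-{2,4-bis(tert-butyldimethylsilyloxy)-3-[(Z)-3-hydroxy-3-methylbut-1-enyl]-6-methoxyphenyl}-3-[4-(tert-butyldimethylsilyloxy)phenyl]prop-2-en-1-one
Conditions: Pd(PPh3)4 (10 mol%), K2CO3 (3 equiv), H2O (3 equiv), CO (1 atm), anisole, 80 °C
Reagents that add atoms: none
Why: Carbonylative Suzuki–Miyaura coupling, the known three-component route from aryl iodides, carbon monoxide and alkenylboron reagents to aryl vinyl ketones, applied here to an electron-rich iodide with two ortho oxygen substituents. Oxidative addition of the C1'–I bond of 11 to zerovalent palladium is followed by migration of the aryl group onto coordinated CO, giving an aroyl complex of divalent palladium; this migration is fast for an electron-rich aryl group and relieves crowding between the metal and the flanking silyloxy and methoxy groups. Carbonate and the small amount of water turn 15 into a borate that hands its styryl group to palladium with retention of the E geometry, and reductive elimination forms the C(=O)–Cα bond. No ring is closed and no stereocentre is created; the E Cα=Cβ bond and the Z C1''=C2'' bond are carried through unchanged from 15 and 11. The step needs carbonylation to outrun direct aryl–alkenyl coupling, and the two ortho substituents secure this by slowing transmetalation at the arylpalladium stage more than CO insertion, while the CO atmosphere keeps the aroyl complex populated. The site of acylation is fixed by the iodine, whose ring position became unambiguous when the lactone opening made the two candidate carbons equivalent. The medium is weakly basic and free of acid, so the tertiary allylic alcohol cannot close onto a neighbouring oxygen, and the side chain, being meta to the reacting carbon, cannot reach the palladium centre.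

Step 9
Reactants: 17 2',4',4-tris-O-TBS derivative of the target
Product: 18 (E)-1-{2,4-dihydroxy-3-[(Z)-3-hydroxy-3-methylbut-1-enyl]-6-methoxyphenyl}-3-(4-hydroxyphenyl)prop-2-en-1-one
Conditions: Bu4NF (3.3 equiv), AcOH (3.5 equiv), THF, 0 °C
Reagents that add atoms: none
Why: Fluoride cleavage of aryl silyl ethers; acetic acid protonates each phenoxide as it is released, so the 2'-oxygen does not add to the enone and the medium never becomes acidic enough to close the Z allylic alcohol onto a phenol. The tertiary alcohol carries no silyl group, so nothing else changes.

## Compound list

1 | 2,4,6-trihydroxybenzaldehyde | O=Cc1c(O)cc(O)cc1O | starting material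
2 | 2,6-dihydroxy-4-methoxybenzaldehyde | COc1cc(O)c(C=O)c(O)c1 | intermediate
3 | ethyl (triphenylphosphoranylidene)acetate | CCOC(=O)C=P(c1ccccc1)(c1ccccc1)c1ccccc1 | starting material
4 | ethyl (E)-3-(2,6-dihydroxy-4-methoxyphenyl)prop-2-enoate | CCOC(=O)/C=C/c1c(O)cc(OC)cc1O | intermediate (not isolated)
5 | ethyl (Z)-3-(2,6-dihydroxy-4-methoxyphenyl)prop-2-enoate | CCOC(=O)/C=C\c1c(O)cc(OC)cc1O | intermediate (not isolated)
6 | 5-hydroxy-7-methoxycoumarin | COc1cc(O)c2ccc(=O)oc2c1 | intermediate
7 | 5-hydroxy-8-iodo-7-methoxycoumarin | COc1cc(O)c2ccc(=O)oc2c1I | intermediate
8 | methylmagnesium bromide | C[Mg]Br | starting material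
9 | (Z)-4-(2,6-dihydroxy-3-iodo-4-methoxyphenyl)but-3-en-2-one | COc1cc(O)c(/C=C\C(C)=O)c(O)c1I | intermediate (not isolated)
10 | 2-[(Z)-3-hydroxy-3-methylbut-1-enyl]-4-iodo-5-methoxybenzene-1,3-diol | COc1cc(O)c(/C=C\C(C)(C)O)c(O)c1I | intermediate
11 | (Z)-4-[2,6-bis(tert-butyldimethylsilyloxy)-3-iodo-4-methoxyphenyl]-2-methylbut-3-en-2-ol | COc1cc(O[Si](C)(C)C(C)(C)C)c(/C=C\C(C)(C)O)c(O[Si](C)(C)C(C)(C)C)c1I | intermediate
12 | 4-iodophenol | Oc1ccc(I)cc1 | starting material
13 | tert-butyl(4-iodophenoxy)dimethylsilane | CC(C)(C)[Si](C)(C)Oc1ccc(I)cc1 | intermediate
14 | vinylboronic acid pinacol ester | C=CB1OC(C)(C)C(C)(C)O1 | starting material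
15 | (E)-2-[4-(tert-butyldimethylsilyloxy)phenyl]ethenylboronic acid pinacol ester | CC(C)(C)[Si](C)(C)Oc1ccc(/C=C/B2OC(C)(C)C(C)(C)O2)cc1 | intermediate
16 | carbon monoxide | [C-]#[O+] | starting material
17 | 2',4',4-tris-O-(tert-butyldimethylsilyl) derivative of the target | COc1cc(O[Si](C)(C)C(C)(C)C)c(/C=C\C(C)(C)O)c(O[Si](C)(C)C(C)(C)C)c1C(=O)/C=C/c1ccc(O[Si](C)(C)C(C)(C)C)cc1 | intermediate
18 | (E)-1-{2,4-dihydroxy-3-[(Z)-3-hydroxy-3-methylbut-1-enyl]-6-methoxyphenyl}-3-(4-hydroxyphenyl)prop-2-en-1-one | COc1cc(O)c(/C=C\C(C)(C)O)c(O)c1C(=O)/C=C/c1ccc(O)cc1 | target

## Step count and least certain steps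

Total: 9 steps. Longest linear sequence: 7 steps (steps 1 to 5, 8 and 9); the boronate branch (steps 6 and 7) has 2 steps.

**Step 8 (key step).** The most likely failure is coupling of the arylpalladium intermediate with 15 before carbon monoxide is taken up. The alternative failure is a stalled oxidative addition, because the iodide is electron-rich and flanked on both sides and CO makes the metal less electron-rich. While the catalyst idles, protodeboronation of 15 and base-induced loss of aryl silyl groups gain ground, the latter followed by oxa-Michael closure of a freed 2'-phenoxide. Palladium hydride species could also isomerise the Z side chain.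

Fallback, from 11 and 13 back to 17: 13 is coupled with acrolein under ligand-free Heck conditions (Pd(OAc)2, NaHCO3, n-Bu4NCl, DMF) to give (E)-3-[4-(tert-butyldimethylsilyloxy)phenyl]prop-2-enal F1. Iodide 11 is treated with i-PrMgCl·LiCl (2.2 equiv, THF, 0 °C); the first equivalent deprotonates the tertiary alcohol and the second effects iodine–magnesium exchange. The arylmagnesium species is kept cold to prevent migration of silicon from oxygen to carbon and is added 1,2 to F1. This gives racemic (E)-1-{2,4-bis(tert-butyldimethylsilyloxy)-3-[(Z)-3-hydroxy-3-methylbut-1-enyl]-6-methoxyphenyl}-3-[4-(tert-butyldimethylsilyloxy)phenyl]prop-2-en-1-ol F2. MnO2 in CH2Cl2 oxidises this doubly activated secondary alcohol to 17 and leaves the tertiary alcohol untouched. The carbinol centre of F2 is destroyed, so its configuration is irrelevant.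

**Step 4.** The second addition may stay incomplete because the intermediate 9 is enolised or remains masked as a cyclic hemiketal alkoxide, and the 5-phenoxide lowers the electrophilicity of the lactone. Conjugate addition at C4, iodine–magnesium exchange with loss of iodine, and dehydrative ring closure of 10 during work-up are further risks.

Fallback, from 6 back to 11, with iodination moved to the end: 6 is silylated (TBSCl, imidazole, DMF) to 5-(tert-butyldimethylsilyloxy)-7-methoxycoumarin F3. With no iodide and no free phenol present, methyllithium with CeCl3 (THF, −78 °C) can be used for the double addition, giving 3-(tert-butyldimethylsilyloxy)-2-[(Z)-3-hydroxy-3-methylbut-1-enyl]-5-methoxyphenol F4. Silylation of the released phenol gives the symmetric (Z)-4-[2,6-bis(tert-butyldimethylsilyloxy)-4-methoxyphenyl]-2-methylbut-3-en-2-ol F5. NIS (1 equiv, NaHCO3, DMF, 0 °C) iodinates one of its two equivalent ring positions and gives 11; the Z alkene, twisted out of the ring plane by the two ortho silyloxy groups, should be the less reactive site. This order also removes any question about the site of iodination on the coumarin.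

**Step 1.** Over-methylation at a second phenol and C-methylation of the phloroglucinol ring may compete, because the three phenols differ only moderately in acidity.

Fallback, from 1 back to 6, with the order reversed: 1 and 3 are heated in N,N-diethylaniline to give 5,7-dihydroxycoumarin F6. Its 7-OH is conjugated para, through C4a and C4=C3, to the lactone carbonyl and is unhindered, whereas the 5-OH sits peri to C4–H. One equivalent of Me2SO4 with K2CO3 in acetone should therefore methylate O7 preferentially and give 6, the purification removing any material methylated on O5.

**Step 7.** Transmetalation of the vinylboronate (the Suzuki pathway) may compete with carbopalladation, and the alkene formed in that way can be arylated again.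

Fallback, from 13 and 14 back to 15, using the competing pathway deliberately: 13 and 14 are coupled under Suzuki conditions (Pd(PPh3)4, K3PO4, dioxane–H2O, 80 °C) to give tert-butyldimethyl(4-vinylphenoxy)silane F7. Cross-metathesis of F7 with a further equivalent of 14, using the second-generation Grubbs catalyst RuCl2(=CHPh)(H2IMes)(PCy3) in CH2Cl2 at 40 °C, then gives the E alkenylboronate 15.

## Further compounds

F1 | step 8 | (E)-3-[4-(tert-butyldimethylsilyloxy)phenyl]prop-2-enal | CC(C)(C)[Si](C)(C)Oc1ccc(/C=C/C=O)cc1
F2 | step 8 | (E)-1-{2,4-bis(tert-butyldimethylsilyloxy)-3-[(Z)-3-hydroxy-3-methylbut-1-enyl]-6-methoxyphenyl}-3-[4-(tert-butyldimethylsilyloxy)phenyl]prop-2-en-1-ol (racemic) | COc1cc(O[Si](C)(C)C(C)(C)C)c(/C=C\C(C)(C)O)c(O[Si](C)(C)C(C)(C)C)c1C(O)/C=C/c1ccc(O[Si](C)(C)C(C)(C)C)cc1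
F3 | step 4 | 5-(tert-butyldimethylsilyloxy)-7-methoxycoumarin | COc1cc(O[Si](C)(C)C(C)(C)C)c2ccc(=O)oc2c1
F4 | step 4 | 3-(tert-butyldimethylsilyloxy)-2-[(Z)-3-hydroxy-3-methylbut-1-enyl]-5-methoxyphenol | COc1cc(O)c(/C=C\C(C)(C)O)c(O[Si](C)(C)C(C)(C)C)c1
F5 | step 4 | (Z)-4-[2,6-bis(tert-butyldimethylsilyloxy)-4-methoxyphenyl]-2-methylbut-3-en-2-ol | COc1cc(O[Si](C)(C)C(C)(C)C)c(/C=C\C(C)(C)O)c(O[Si](C)(C)C(C)(C)C)c1
F6 | step 1 | 5,7-dihydroxycoumarin | Oc1cc(O)c2ccc(=O)oc2c1
F7 | step 7 | tert-butyldimethyl(4-vinylphenoxy)silane | CC(C)(C)[Si](C)(C)Oc1ccc(C=C)cc1
A1 | alternative 1 | 5-methoxy-2-[(Z)-3-methyl-3-(triethylsilyloxy)but-1-enyl]-3-(triisopropylsilyloxy)phenol | COc1cc(O)c(/C=C\C(C)(C)O[Si](CC)(CC)CC)c(O[Si](C(C)C)(C(C)C)C(C)C)c1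
A2 | alternative 1 | 3-methoxycyclobut-2-en-1-one | COC1=CC(=O)C1
A3 | alternative 1 | (Z)-triethyl{[2-methyl-6-(triisopropylsilyloxy)hex-3-en-5-yn-2-yl]oxy}silane | CC[Si](CC)(CC)OC(C)(C)/C=C\C#CO[Si](C(C)C)(C(C)C)C(C)C
A4 | alternative 2 | eight-membered benzo-fused cyclic diisopropylsilylene ketal joining one phenol oxygen to the C3'' oxygen across the Z alkene, the other phenol oxygen carrying a diisopropyl(2-methylbut-3-en-2-yloxy)silyl group | COc1cc2O[Si](C(C)C)(C(C)C)OC(C)(C)/C=C\c2c(O[Si](C(C)C)(C(C)C)OC(C)(C)C=C)c1
A5 | alternative 2 | 5-methoxy-2-vinylbenzene-1,3-diol bis[diisopropyl(2-methylbut-3-en-2-yloxy)silyl] ether | COc1cc(O[Si](C(C)C)(C(C)C)OC(C)(C)C=C)c(C=C)c(O[Si](C(C)C)(C(C)C)OC(C)(C)C=C)c1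
A6 | alternative 3 | 4-(1-hydroxyethyl)-2-[(Z)-3-hydroxy-3-methylbut-1-enyl]-5-methoxybenzene-1,3-diol (racemic) | COc1cc(O)c(/C=C\C(C)(C)O)c(O)c1C(C)O
A7 | alternative 3 | 5-hydroxy-8-(1-hydroxyethyl)-7-methoxycoumarin (racemic) | COc1cc(O)c2ccc(=O)oc2c1C(C)O
A8 | alternative 3 | 1-{2,4-dihydroxy-3-[(Z)-3-hydroxy-3-methylbut-1-enyl]-6-methoxyphenyl}ethanone | COc1cc(O)c(/C=C\C(C)(C)O)c(O)c1C(C)=O
A9 | alternative 3 | 4-hydroxybenzaldehyde | O=Cc1ccc(O)cc1
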